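**Plan**

- Retrosynthetic cuts, in order: the isovalerate O–acyl bond at C1′; the C4–C4a bond of the pyranone together with the lactone acyl–O1 bond (back to a phenol and propiolic acid); the C2′–C3′ ketone–isopropenyl bond; the C8–C1′ aryl–carbinol bond.
- Enabling feature: C8 of the coumarin is C2 of 3,4-dimethoxyphenol and lies between two oxygen-bearing carbons (C8a–O1 and C7–OMe), so it is lithiated selectively. C4a is the only unsubstituted carbon ortho to O1 and is para to the C7 methoxy group, so the pyranone ring O1–C2–C3–C4–C4a–C8a can be annulated last, after all organometallic chemistry.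
- Forward: the benzene ring is bought. The side chain is joined at C2 of the MOM ether (lithiation, oxalate) and taken to the silyl-protected α-hydroxy enone through a Weinreb amide. The phenol is freed and esterified with propiolic acid, and the pyranone, the only ring formed, is closed by gold catalysis. Desilylation and isovalerate formation finish the route.
- Stereochemistry: the single centre C1′ (R) comes from catalyst-controlled asymmetric transfer hydrogenation of the aryl glyoxylate and is carried as alkoxide or silyl ether through every basic step.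

Key step: step 9

Remark: the transfer hydrogenation in step 3 is run with whichever catalyst enantiomer delivers the drawn alcohol; the configuration of 6 is to be confirmed (Mosher esters) before material is carried forward.

**Route**

Step 1
Reactants: 1 3,4-dimethoxyphenol
Product: 2 1,2-dimethoxy-4-(methoxymethoxy)benzene
Conditions: MOMCl, iPr2NEt, CH2Cl2, 0 °C → rt
Reagents that add atoms: chloromethyl methyl ether (MOMCl), COCCl
Why: O-alkylation of the phenol with the α-chloro ether (Williamson-type acetal formation) is routine and installs a group that both protects O1 and directs metalation.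

Step 2
Reactants: 2 1,2-dimethoxy-4-(methoxymethoxy)benzene; 3 diethyl oxalate
Product: 5 ethyl 2-[2,3-dimethoxy-6-(methoxymethoxy)phenyl]-2-oxoacetate, via aryllithium 4 (not isolated)
Conditions: n-BuLi, TMEDA, THF, 0 °C; then cannulated into (CO2Et)2 (3 equiv), THF, −78 °C; aq. NH4Cl
Reagents that add atoms: none
Why: Directed ortho-metalation removes the C2 proton, which is coordinated and acidified by both the OMOM and the 3-OMe oxygen, and inverse addition of the aryllithium to excess diethyl oxalate at −78 °C should stop at the α-keto ester because the tetrahedral adduct persists until the quench.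

Step 3
Reactants: 5 ethyl 2-[2,3-dimethoxy-6-(methoxymethoxy)phenyl]-2-oxoacetate
Product: 6 ethyl (2R)-2-[2,3-dimethoxy-6-(methoxymethoxy)phenyl]-2-hydroxyacetate
Conditions: RuCl(p-cymene)(TsDPEN) (1 mol%, enantiomer as required for (R)-6), HCO2H/Et3N (5:2), DMF, rt
Reagents that add atoms: none
Why: Noyori–Ikariya asymmetric transfer hydrogenation of the activated aryl ketone delivers hydride through the outer-sphere six-membered transition state to the face selected by the TsDPEN ligand, which should set C1′ as (R), while the ester and the acetal are untouched.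

Step 4
Reactants: 6 ethyl (2R)-2-[2,3-dimethoxy-6-(methoxymethoxy)phenyl]-2-hydroxyacetate
Product: 7 (2R)-2-[2,3-dimethoxy-6-(methoxymethoxy)phenyl]-2-hydroxy-N-methoxy-N-methylacetamide
Conditions: MeNH(OMe)·HCl, iPrMgCl, THF, −20 → 0 °C
Reagents that add atoms: N,O-dimethylhydroxylamine hydrochloride, CNOC.Cl
Why: Aminolysis of the ester by the chloromagnesium amide of N,O-dimethylhydroxylamine (Weinreb amide formation) is established for free α-hydroxy esters, and the magnesium alkoxide formed first shields the benzylic α-proton from enolisation so that the configuration is retained.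

Step 5
Reactants: 7 (2R)-2-[2,3-dimethoxy-6-(methoxymethoxy)phenyl]-2-hydroxy-N-methoxy-N-methylacetamide
Product: 8 (2R)-2-[(tert-butyldimethylsilyl)oxy]-2-[2,3-dimethoxy-6-(methoxymethoxy)phenyl]-N-methoxy-N-methylacetamide
Conditions: TBSCl, imidazole, DMAP (cat.), DMF, rt → 40 °C
Reagents that add atoms: tert-butyldimethylsilyl chloride (TBSCl), CC(C)(C)[Si](C)(C)Cl
Why: Imidazole-promoted silylation (Corey conditions) of the secondary carbinol is neutral enough to leave the aryl acetal and the stereocentre intact, and the resulting ether survives the Grignard step and is a poor leaving group next to the later free phenol.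

Step 6
Reactants: 8 (2R)-2-[(tert-butyldimethylsilyl)oxy]-2-[2,3-dimethoxy-6-(methoxymethoxy)phenyl]-N-methoxy-N-methylacetamide
Product: 10 (2R)-2-[(tert-butyldimethylsilyl)oxy]-2-(6-hydroxy-2,3-dimethoxyphenyl)-N-methoxy-N-methylacetamide, via aryl trimethylsilyl ether 9 (not isolated)
Conditions: TMSOTf, 2,2′-bipyridyl, MeCN, 0 °C → rt; then H2O
Reagents that add atoms: none
Why: Silyl triflate/2,2′-bipyridyl cleavage of aromatic MOM ethers runs under non-acidic conditions through the aryl trimethylsilyl ether, which water hydrolyses, so the secondary TBS ether, the Weinreb amide and the methyl ethers should be spared, and doing it before the enone exists keeps Lewis acid and pyridine nucleophiles away from a Michael acceptor.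

Step 7
Reactants: 10 (2R)-2-[(tert-butyldimethylsilyl)oxy]-2-(6-hydroxy-2,3-dimethoxyphenyl)-N-methoxy-N-methylacetamide; 11 isopropenylmagnesium bromide
Product: 13 2-[(1R)-1-[(tert-butyldimethylsilyl)oxy]-3-methyl-2-oxobut-3-en-1-yl]-3,4-dimethoxyphenol, via magnesium hemiaminal chelate 12 (not isolated)
Conditions: isopropenylMgBr (3.5 equiv), THF, −20 → 0 °C; sat. aq. NH4Cl, 0 °C
Reagents that add atoms: none
Why: Weinreb ketone synthesis: after deprotonation of the phenol the alkenyl Grignard reagent adds once to the amide, the five-membered magnesium chelate holds until the quench so that no tertiary alcohol forms, and α-silyloxy Weinreb amides are known to give ketones without loss of configuration.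

Step 8
Reactants: 13 2-[(1R)-1-[(tert-butyldimethylsilyl)oxy]-3-methyl-2-oxobut-3-en-1-yl]-3,4-dimethoxyphenol; 14 propiolic acid
Product: 15 2-[(1R)-1-[(tert-butyldimethylsilyl)oxy]-3-methyl-2-oxobut-3-en-1-yl]-3,4-dimethoxyphenyl prop-2-ynoate
Conditions: DCC, DMAP (5 mol%), CH2Cl2, −20 → 0 °C
Reagents that add atoms: none
Why: Steglich esterification of the phenol with propiolic acid at low temperature is the standard entry to aryl propiolates and is mild enough for the enolisable C1′ centre, the low DMAP loading limiting conjugate addition to the ynoate.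

Step 9
Reactants: 15 2-[(1R)-1-[(tert-butyldimethylsilyl)oxy]-3-methyl-2-oxobut-3-en-1-yl]-3,4-dimethoxyphenyl prop-2-ynoate
Product: 16 8-[(1R)-1-[(tert-butyldimethylsilyl)oxy]-3-methyl-2-oxobut-3-en-1-yl]-6,7-dimethoxy-2H-chromen-2-one
Conditions: [JohnPhosAu(NCMe)]SbF6 (5 mol%), ClCH2CH2Cl, rt
Reagents that add atoms: none
Why: The cationic phosphine–gold(I) centre binds the terminal alkyne of the ynoate, whose ester polarisation makes the terminal carbon the electrophilic site; the arene carbon ortho to the ester oxygen and para to the 3-methoxy group attacks it anti to gold in a Friedel–Crafts manner, the Wheland intermediate rearomatises, and protodeauration of the vinylgold species releases the coumarin and returns the catalyst. The closest known reaction is the gold(I)-catalysed intramolecular hydroarylation of electron-rich aryl propiolates to coumarins. The pyranone ring closes in the 6-endo-dig mode by forming the C4–C4a bond. No stereocentre is created, and the C1′ centre is a spectator because the medium is non-basic and at ambient temperature, which gives no path to enolisation. Regioselectivity is fixed because the second ortho carbon carries the side chain and ipso attack would require a spiro five-membered closure on a less activated carbon; chemoselectivity rests on the alkynophilicity of gold, which should leave the electron-poor 1,1-disubstituted enone, the ketone and the silyl ether untouched.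

Step 10
Reactants: 16 8-[(1R)-1-[(tert-butyldimethylsilyl)oxy]-3-methyl-2-oxobut-3-en-1-yl]-6,7-dimethoxy-2H-chromen-2-one
Product: 17 8-[(1R)-1-hydroxy-3-methyl-2-oxobut-3-en-1-yl]-6,7-dimethoxy-2H-chromen-2-one
Conditions: HF·pyridine, pyridine, THF, 0 °C → rt (plastic vessel); used directly
Reagents that add atoms: none
Why: Fluoride-induced Si–O cleavage with pyridine-buffered HF is mildly acidic, so the coumarin lactone, the enone and the base-sensitive α-ketol stereocentre should survive.

Step 11
Reactants: 17 8-[(1R)-1-hydroxy-3-methyl-2-oxobut-3-en-1-yl]-6,7-dimethoxy-2H-chromen-2-one; 18 3-methylbutanoic anhydride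
Product: 19 (1R)-1-(6,7-dimethoxy-2-oxo-2H-chromen-8-yl)-3-methyl-2-oxobut-3-en-1-yl 3-methylbutanoate
Conditions: (iBuCO)2O, pyridine, DMAP (5 mol%), CH2Cl2, −20 → 0 °C
Reagents that add atoms: none
Why: DMAP-catalysed acylation with the anhydride in pyridine (nucleophilic catalysis via the acylpyridinium ion) esterifies the secondary carbinol with retention, and the weak base, low temperature and short reaction time are chosen to avoid enolisation of the benzylic α-acyloxy ketone.

**Compound list**

1 | 3,4-dimethoxyphenol | COc1ccc(O)cc1OC | starting material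
2 | 1,2-dimethoxy-4-(methoxymethoxy)benzene | COCOc1ccc(OC)c(OC)c1 | intermediate
3 | diethyl oxalate | CCOC(=O)C(=O)OCC | starting material
4 | [2,3-dimethoxy-6-(methoxymethoxy)phenyl]lithium (aryllithium) | [Li]c1c(OCOC)ccc(OC)c1OC | intermediate
5 | ethyl 2-[2,3-dimethoxy-6-(methoxymethoxy)phenyl]-2-oxoacetate | CCOC(=O)C(=O)c1c(OCOC)ccc(OC)c1OC | intermediate
6 | ethyl (2R)-2-[2,3-dimethoxy-6-(methoxymethoxy)phenyl]-2-hydroxyacetate | CCOC(=O)[C@H](O)c1c(OCOC)ccc(OC)c1OC | intermediate
7 | (2R)-2-[2,3-dimethoxy-6-(methoxymethoxy)phenyl]-2-hydroxy-N-methoxy-N-methylacetamide | CON(C)C(=O)[C@H](O)c1c(OCOC)ccc(OC)c1OC | intermediate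
8 | (2R)-2-[(tert-butyldimethylsilyl)oxy]-2-[2,3-dimethoxy-6-(methoxymethoxy)phenyl]-N-methoxy-N-methylacetamide | CON(C)C(=O)[C@H](O[Si](C)(C)C(C)(C)C)c1c(OCOC)ccc(OC)c1OC | intermediate
9 | (2R)-2-[(tert-butyldimethylsilyl)oxy]-2-[2,3-dimethoxy-6-(trimethylsilyloxy)phenyl]-N-methoxy-N-methylacetamide (aryl trimethylsilyl ether) | CON(C)C(=O)[C@H](O[Si](C)(C)C(C)(C)C)c1c(O[Si](C)(C)C)ccc(OC)c1OC | intermediate
10 | (2R)-2-[(tert-butyldimethylsilyl)oxy]-2-(6-hydroxy-2,3-dimethoxyphenyl)-N-methoxy-N-methylacetamide | CON(C)C(=O)[C@H](O[Si](C)(C)C(C)(C)C)c1c(O)ccc(OC)c1OC | intermediate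
11 | isopropenylmagnesium bromide (prop-1-en-2-ylmagnesium bromide, commercial THF solution) | C=C(C)[Mg]Br | starting material
12 | bis(bromomagnesium) phenoxide/hemiaminal alkoxide adduct of 10 with 11 (magnesium hemiaminal chelate; hemiaminal carbon unassigned) | C=C(C)C(O[Mg]Br)(N(C)OC)[C@H](O[Si](C)(C)C(C)(C)C)c1c(O[Mg]Br)ccc(OC)c1OC | intermediate
13 | 2-[(1R)-1-[(tert-butyldimethylsilyl)oxy]-3-methyl-2-oxobut-3-en-1-yl]-3,4-dimethoxyphenol | C=C(C)C(=O)[C@H](O[Si](C)(C)C(C)(C)C)c1c(O)ccc(OC)c1OC | intermediate
14 | propiolic acid (prop-2-ynoic acid) | C#CC(=O)O | starting material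
15 | 2-[(1R)-1-[(tert-butyldimethylsilyl)oxy]-3-methyl-2-oxobut-3-en-1-yl]-3,4-dimethoxyphenyl prop-2-ynoate | C=C(C)C(=O)[C@H](O[Si](C)(C)C(C)(C)C)c1c(OC)c(OC)ccc1OC(=O)C#C | intermediate
16 | 8-[(1R)-1-[(tert-butyldimethylsilyl)oxy]-3-methyl-2-oxobut-3-en-1-yl]-6,7-dimethoxy-2H-chromen-2-one | C=C(C)C(=O)[C@H](O[Si](C)(C)C(C)(C)C)c1c(OC)c(OC)cc2ccc(=O)oc12 | intermediate
17 | 8-[(1R)-1-hydroxy-3-methyl-2-oxobut-3-en-1-yl]-6,7-dimethoxy-2H-chromen-2-one | C=C(C)C(=O)[C@H](O)c1c(OC)c(OC)cc2ccc(=O)oc12 | intermediate
18 | 3-methylbutanoic anhydride (isovaleric anhydride) | CC(C)CC(=O)OC(=O)CC(C)C | starting material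
19 | (1R)-1-(6,7-dimethoxy-2-oxo-2H-chromen-8-yl)-3-methyl-2-oxobut-3-en-1-yl 3-methylbutanoate | C=C(C)C(=O)[C@H](OC(=O)CC(C)C)c1c(OC)c(OC)cc2ccc(=O)oc12 | target

**Step count and risks**

Total steps: 11. Longest linear sequence: 11 steps (from 1).

Steps most likely to fail:

Step 3. The doubly ortho-substituted aryl ring is twisted out of conjugation with the ketone, so the enantiofacial discrimination of the transfer hydrogenation may be poor. The fallback sets out from 5 and replaces catalyst control by resolution. Reduction with NaBH4 in EtOH at 0 °C should give racemic ethyl 2-[2,3-dimethoxy-6-(methoxymethoxy)phenyl]-2-hydroxyacetate F1. Lipase-mediated kinetic resolution (Burkholderia cepacia lipase, vinyl acetate, MTBE, 30–40 °C) should then acetylate the (S)-enantiomer, as expected from Kazlauskas' rule with the aryl group as the large substituent, to ethyl (2S)-2-(acetyloxy)-2-[2,3-dimethoxy-6-(methoxymethoxy)phenyl]acetate F2. The unreacted (R)-alcohol, separated by chromatography, is 6, where the route is rejoined.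

Step 6. Silyl exchange or loss of the secondary TBS ether, or incomplete cleavage of the hindered aryl acetal, may occur under the silyl triflate conditions. The fallback sets out from 7 and removes the acetal before any silyl ether is present. Acid methanolysis (HCl, MeOH, rt) should give (2R)-2-hydroxy-2-(6-hydroxy-2,3-dimethoxyphenyl)-N-methoxy-N-methylacetamide F3. Silylation of both hydroxyls (TBSCl in excess, imidazole, DMF) should give (2R)-2-[(tert-butyldimethylsilyl)oxy]-2-[6-[(tert-butyldimethylsilyl)oxy]-2,3-dimethoxyphenyl]-N-methoxy-N-methylacetamide F4. The much more labile aryl silyl ether is then cleaved selectively (KHF2, MeOH, rt), which returns the route to 10.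

Step 11. Base-mediated enolisation of the benzylic α-acyloxy ketone during acylation, or acyloin-type isomerisation of the free α-hydroxy ketone while it is handled, would erode the configuration at C1′. The fallback sets out from 16 and avoids both the free ketol and any base. The silyl ether is converted directly into the ester with 18 and a catalytic metal triflate (Bi(OTf)3 or Sc(OTf)3, MeCN, 0 °C → rt), the silyl group being transferred to the carboxylate with the C–O bond untouched. This arrives at 19 and makes no new compound (F0).

Further compounds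
F1 | step 3 | racemic ethyl 2-[2,3-dimethoxy-6-(methoxymethoxy)phenyl]-2-hydroxyacetate | CCOC(=O)C(O)c1c(OCOC)ccc(OC)c1OC
F2 | step 3 | ethyl (2S)-2-(acetyloxy)-2-[2,3-dimethoxy-6-(methoxymethoxy)phenyl]acetate | CCOC(=O)[C@@H](OC(C)=O)c1c(OCOC)ccc(OC)c1OC
F3 | step 6 | (2R)-2-hydroxy-2-(6-hydroxy-2,3-dimethoxyphenyl)-N-methoxy-N-methylacetamide | CON(C)C(=O)[C@H](O)c1c(O)ccc(OC)c1OC
F4 | step 6 | (2R)-2-[(tert-butyldimethylsilyl)oxy]-2-[6-[(tert-butyldimethylsilyl)oxy]-2,3-dimethoxyphenyl]-N-methoxy-N-methylacetamide | CON(C)C(=O)[C@H](O[Si](C)(C)C(C)(C)C)c1c(O[Si](C)(C)C(C)(C)C)ccc(OC)c1OC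
F0 | step 11 | none | none
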